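## Analysis of the target

Atom labels used throughout: ring A is the left tropolone (a1 C–CH3, a2 H, a3 C=O, a4 C–OH, a5 H, a6 C–O1, a7 C–C4). Ring B is its pyran (O1, C2, C3, C4), C5–C8 is the diene, ring C is the right pyran (O1', C2', C3', C4'), and ring D is the right tropolone (d1–d7, substituted like a1–a7).

The target is an unsymmetrical pair of 8-hydroxy-5-methyl-3,4-dihydrocyclohepta[b]pyran-7(2H)-ones joined from C2 to C2' by an (E,E)-buta-1,3-diene. It has three stereocentres. C2 (R) and C3 (R) are neighbours on ring B, with the C3 methyl trans to the dienyl group. C2' (R) sits alone on ring C, five bonds from C2 across a planar diene, so neither half can control the other and each must be set in the absolute sense. The tropolones are vinylogous acids that chelate metals. The O1–C2 and O1'–C2' bonds are secondary allylic (in the target dienylic) ethers of a vinylogous-acid oxygen, so they are open to ionisation by acid, to π-allyl formation by low-valent palladium, and to elimination whenever negative charge appears at C5/C7 or C8/C6. The hard part is to build two penta-substituted troponoid rings with the C=O/OH pair correctly placed relative to methyl, oxygen and CH2, and to join the halves without carbanion chemistry next to those ethers.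

The strategy rests on ring D. Its atoms d5, d6, d7, d1 carry H, O, C and CH3 in exactly the order found at C7, C7a, C4a, C5 of a 5-methyl-3,4-dihydro-2H-furo[3,4-b]pyran, and d2–d3–d4 is a three-carbon unit with a ketone and an adjacent oxygen. A methoxy-substituted oxyallyl unit added across the two furan α-carbons therefore gives ring D at the right oxidation level once the furan oxygen is lost by dehydration. Ring A has the same pattern, so the same annulation serves both halves.

## Retrosynthetic reasoning

**35 to 34.** The last bonds cut are the two O–CH3 bonds. The tropolones stay as methyl ethers until the end because free tropolones would bind the chromium, ruthenium and palladium reagents needed earlier. The forward step must remove two methyl groups without ionising the dienylic C2–O1 and C2'–O1' bonds.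

**34 to 18 and 33.** The diene is cut at C6–C7, the single bond between two preformed (E)-alkenes, giving iodoalkene 18 and alkenylboronate 33. A cut at C5=C6 or C7=C8 was considered first and set aside. Any olefination there needs a carbanion at C5/C7 or C6/C8, which is β or vinylogously β to an oxygen leaving group on a tropone and would open ring B or C by elimination; it would also expose the α-oxygenated aldehyde 17 to strong base. Cross-coupling at C6–C7 keeps both alkene geometries and joins two halves of similar size. The forward reaction must be fast enough at room temperature to outrun π-allyl ionisation.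

**18 back to 15, and 33 back to 32.** Iodoalkene 18 comes from aldehyde 17 by a non-basic chromium iodo-olefination that forms C7=C8. Aldehyde 17 comes from alcohol 16, and 16 from silyl ether 15. Boronate 33 comes from the vinyl compound 32 by cross-metathesis, which adds C6 together with boron. These handles are adjusted only after each troponoid ring is complete, so the annulation sees nothing but a silyl ether or a terminal alkene.

**15 to 14, and 32 to 31.** The aromatic ring is traced back to an oxygen-bridged ketone by adding the elements of a dehydration across d1 and d5. In the forward direction two β-eliminations flanking the d3 ketone expel the bridge oxygen, with no change of oxidation state.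

**14 to 11 and 13, and 31 to 30 and 13 (key disconnection).** The bonds d4–d5 and d1–d2 are cut. This splits ring D into the four-carbon furan edge, which already carries O1', C4' and CH3 in the right places, and a three-carbon unit that brings both oxygens. Cutting elsewhere would leave a seven-membered ring to be closed without this built-in placement of substituents. The gain is that both tropolone rings come from one small reagent, with the regiochemistry written into the furan. The forward reaction must bond the methoxy terminus to C7 of the furan and close at C5.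

**11 to 10, and 30 to 29.** The pyran ring is opened at O1'–C2' (O1–C2). In the forward direction the enol oxygen of a furan-3(2H)-one displaces an activated secondary alcohol with inversion. This bond is chosen because the furanone oxygen is the only nucleophilic site that can reach C2' (carbon alkylation would need a bridgehead alkene), and because inversion lets an (S)-carbinol from the chiral pool serve in 10 and a syn aldol pattern serve in 29.

**10 back to 1 and 3.** The furanone 8 is opened at its ring O–CH2 bond to a bromomethyl diketone, made by terminal bromination of the bis(silyl enol ether) 6; this fixes where the halogen goes. Diketone 4 comes from 3 and iodide 2 by C-alkylation (bond C4'–C4a), and 2 from alcohol 1. The acetonide is kept through all basic steps and exchanged for a primary silyl ether (8 to 9 to 10) only once the furanone is in place, because a free diol next to a 1,3-diketone would form bicyclic ketals.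

**29 back to 19, 20 and 3.** The same sequence leads from 29 through 27 and 25 to iodide 24 and 3. Iodide 24 comes from 23, 22 and 21, and 21 from 19 and 20 by cutting C2–C3 in the aldol sense. The syn aldol pattern followed by inversion at C2 gives the trans C2/C3 relationship of ring B.

**13 to 12.** The three-carbon partner is the kinetic silyl enol ether of 12.

## Alternatives that were turned down

**Alternative 1:** The cut is at C2–C5 and C2'–C8. The halves are the tropone-fused pyran-4-ones A3 (3-methyl) and A4, and the diene is the (E,E)-dienyl bis(boronate) A2. In the forward key step a hydroxo-rhodium catalyst (monovalent rhodium) with a chiral diene ligand transfers one alkenyl end to C2 of A3 and then the other to C2' of A4 in one flask, giving the bis(pyran-4-one) A1.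
- For: it is the most convergent plan. The diene geometry is bought, C2 and C2' are set by the catalyst, and C3 can settle trans by enolate protonation.
- Against: A3 is an α-substituted, doubly vinylogous ester and a poor acceptor, so the order of the two additions and the absence of homo-coupling must be forced. The adducts are β-aryloxy ketones whose C2–O1 bonds can open by retro-oxa-Michael reaction and racemise. A1 carries two extra carbonyl groups (C4, C4') that must be reduced to CH2 beside two tropone carbonyls and a diene. A3 and A4 must themselves be made, so the troponoid ring construction is not addressed.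
- Comparison: it is stronger on convergence and on catalytic stereocontrol. The chosen strategy instead builds the tropolone rings themselves, with C4/C4' already as CH2 and no carbonyl next to the stereocentres.

**Alternative 2:** The cut is at C4–a7 and C4'–d7. The chain is the tetraene bis(silyl ether) A6 and both rings come from the bromotroponoid A7. In the forward key step a dialkylborane hydroborates the isopropenyl and vinyl ends (setting C3 by induction from C2), and both alkylboranes couple with A7 under palladium catalysis (a divalent palladium precatalyst reduced in the flask to zerovalent palladium), giving A5. Rings B and C would then have to close by oxygen attack on the methoxy-bearing tropone carbons.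
- For: it is two-directional and short, uses one troponoid twice, and has the diene and C2/C2' in place early. Anti-selective hydroboration would match the trans ring after a retentive closure.
- Against: A7, with bromine, two methoxy groups and methyl correctly placed, is a problem at least as large as one half of the chosen route. Hydroboration must distinguish the terminal alkenes from the internal diene and give high acyclic 1,2-induction. A hindered bromide flanked on both sides must couple twice. The pyran closures need alkoxide chemistry on dienylic carbinols.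
- Comparison: it is stronger on step count on paper. The chosen route offers tropolone regiochemistry defined by furan substitution and a C3 centre from an auxiliary aldol instead of acyclic substrate control.

**Alternative 3:** The cut is at a4–a5 and a6–a7, with ring B formed at the same time through the O1 tether. The precursor is the acetoxypyranone A9 carrying an ethynyl ether on the C2 oxygen. In the forward key step base-induced loss of acetate gives a 3-oxidopyrylium ylide that adds across the tethered ynol ether, giving the oxygen-bridged cycloheptadienone A8. Acid opening of the bridge would give the free tropolone directly.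
- For: the tether enforces the regiochemistry, which is stronger than the electronic control relied on in the chosen step. Rings A and B form together, and no O-methyl group has to be removed at the end.
- Against: a secondary alkynyl ether is fragile to acid and heat and laborious to install on a hindered carbinol. A9 needs an oxidative furan-to-pyranone rearrangement on a functionalised furan. The whole sequence is needed once per half, and A8 leads back to the same junction problem.
- Comparison: it is stronger on regiocontrol and on the final deprotection. The chosen strategy offers robust precursors, one small reagent for both halves, and a pyran ring closed by a reliable displacement before the annulation.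

Key step: step 9

Remark: the tropolones are written in the tautomer of the target drawing (C7=O, C8–OH); the methyl ethers from 15 and 32 onward are single constitutional isomers fixed by the annulation.

Remark: in furo[3,4-b]pyran numbering the methyl-bearing α-carbon of 11 and 30 is C5 (next to C4a) and the free α-carbon is C7 (next to C7a).

## Steps

Step 1
Reactants: 1 (S)-2-(2,2-dimethyl-1,3-dioxolan-4-yl)ethanol
Product: 2 (S)-4-(2-iodoethyl)-2,2-dimethyl-1,3-dioxolane
Conditions: I2, PPh3, imidazole, CH2Cl2, 0 °C to rt
Reagents that add atoms: iodine, II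
Why: Appel-type iodination of a primary alcohol; imidazole buffers the acid so the acetonide survives, and the stereocentre is not touched.

Step 2
Reactants: 2 (S)-4-(2-iodoethyl)-2,2-dimethyl-1,3-dioxolane; 3 acetylacetone (pentane-2,4-dione)
Product: 4 3-{2-[(4S)-2,2-dimethyl-1,3-dioxolan-4-yl]ethyl}pentane-2,4-dione
Conditions: 3 (2 equiv), K2CO3, acetone, reflux
Reagents that add atoms: none
Why: C-alkylation of a β-diketone enolate by an unhindered primary iodide (SN2), forming C4'–C4a; excess 3 should suppress dialkylation.

Step 3
Reactants: 4 3-{2-[(4S)-2,2-dimethyl-1,3-dioxolan-4-yl]ethyl}pentane-2,4-dione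
Product: 6 3-{2-[(4S)-2,2-dimethyl-1,3-dioxolan-4-yl]ethyl}-2,4-bis(trimethylsilyloxy)penta-1,3-diene (enol ether isomers), via mono silyl enol ether 5 (not isolated)
Conditions: Me3SiCl, Et3N, DMF, rt; pentane extraction; then LiN(iPr)2, THF, −78 °C; Me3SiCl
Reagents that add atoms: chlorotrimethylsilane, C[Si](C)(C)Cl
Why: Stepwise double enol silylation of a 1,3-diketone to a 1,3-bis(silyloxy)diene; 4 is symmetric about C3, so deprotonation of either methyl gives the same diene, and the acetonide is inert to these basic conditions.

Step 4
Reactants: 6 3-{2-[(4S)-2,2-dimethyl-1,3-dioxolan-4-yl]ethyl}-2,4-bis(trimethylsilyloxy)penta-1,3-diene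
Product: 8 4-{2-[(4S)-2,2-dimethyl-1,3-dioxolan-4-yl]ethyl}-5-methylfuran-3(2H)-one, via bromo ketone silyl enol ether 7 (not isolated)
Conditions: N-bromosuccinimide, THF, −78 °C; then K2CO3, MeOH, 0 °C
Reagents that add atoms: N-bromosuccinimide, O=C1CCC(=O)N1Br (its bromine is present in 7 only and leaves as bromide on ring closure)
Why: Electrophilic halogenation of a 1,3-bis(silyloxy)diene goes to the terminal carbon, not the hindered C3; methanolysis then frees the enolate, whose oxygen displaces bromide (5-exo-tet O-alkylation) to give the furan-3(2H)-one.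

Step 5
Reactants: 8 4-{2-[(4S)-2,2-dimethyl-1,3-dioxolan-4-yl]ethyl}-5-methylfuran-3(2H)-one
Product: 9 4-[(3S)-3,4-dihydroxybutyl]-5-methylfuran-3(2H)-one
Conditions: AcOH/H2O/THF, 40 °C
Reagents that add atoms: none
Why: Acid hydrolysis of the acetonide; the vinylogous-ester carbonyl of the furanone is not electrophilic enough to ketalise with the diol, which is why the diol is released only at this stage.

Step 6
Reactants: 9 4-[(3S)-3,4-dihydroxybutyl]-5-methylfuran-3(2H)-one
Product: 10 4-[(3S)-3-hydroxy-4-(triisopropylsilyloxy)butyl]-5-methylfuran-3(2H)-one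
Conditions: iPr3SiCl, imidazole, CH2Cl2, 0 °C
Reagents that add atoms: chlorotriisopropylsilane, CC(C)[Si](Cl)(C(C)C)C(C)C
Why: Selective silylation of the primary hydroxyl by a bulky silyl chloride leaves the secondary carbinol free for the ring closure.

Step 7
Reactants: 10 4-[(3S)-3-hydroxy-4-(triisopropylsilyloxy)butyl]-5-methylfuran-3(2H)-one
Product: 11 triisopropyl{[(2R)-5-methyl-3,4-dihydro-2H-furo[3,4-b]pyran-2-yl]methoxy}silane
Conditions: PBu3, 1,1'-(azodicarbonyl)dipiperidine (ADDP), toluene, 0 °C to rt, 0.02 M; chromatography on Et3N-deactivated silica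
Reagents that add atoms: none
Why: Intramolecular Mitsunobu etherification: the 3-hydroxyfuran tautomer of the furanone is the acidic partner, and its oxygen displaces the activated secondary alcohol (6-exo-tet SN2) with inversion, turning (S) into (R) at C2'. Carbon alkylation at the furanone CH2 would need a bridgehead alkene and is excluded; the more basic PBu3/ADDP betaine is chosen because the furanone is only weakly acidic.

Step 8
Reactants: 12 1,1-dimethoxyacetone
Product: 13 3,3-dimethoxy-2-(trimethylsilyloxy)prop-1-ene
Conditions: LiN(iPr)2, THF, −78 °C; Me3SiCl; distillation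
Reagents that add atoms: chlorotrimethylsilane, C[Si](C)(C)Cl
Why: Kinetic enolisation at the methyl group (the acetal CH is tertiary and slower to deprotonate) and O-silylation give the silyl enol ether used in steps 9 and 22.

Step 9
Reactants: 11 triisopropyl{[(2R)-5-methyl-3,4-dihydro-2H-furo[3,4-b]pyran-2-yl]methoxy}silane; 13 3,3-dimethoxy-2-(trimethylsilyloxy)prop-1-ene
Product: 14 oxygen-bridged adduct, a 2-methoxy-5-methyl-8-oxabicyclo[3.2.1]oct-6-en-3-one fused to ring C (C4' on C6 and O1' on C7 of the bicycle; bridgeheads d5 with H and d1 with CH3; (R) at C2' bearing CH2OSi(iPr)3; mixture of diastereomers at d1, d4, d5)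
Conditions: 13 (1.5 equiv), Me3SiOTf (10 mol %), CH2Cl2, −78 °C; Et3N quench
Reagents that add atoms: none
Why: Acetal ionisation followed by a stepwise (4+3) cycloaddition: catalytic Me3SiOTf removes one methoxy group of 13 and gives the 1-methoxy-2-(trimethylsilyloxy)allyl cation, best read as an oxocarbenium ion that carries a silyl enol ether. C7 of 11 (atom d5), the free α-carbon next to the O1' alkoxy group and so the most nucleophilic and least hindered furan position, attacks the methoxy-bearing carbon and forms d4–d5. The furan-derived oxocarbenium ion, with its charge at C5 (d1) held by the ring oxygen and the methyl group, is then captured by the enol ether CH2 (d2), which forms d1–d2 and releases the silyl cation to carry the chain. The closest known reaction type is the silyl-triflate-catalysed (4+3) cycloaddition of furans with alkoxy-substituted 2-silyloxyallyl cations to 2-alkoxy-8-oxabicyclo[3.2.1]oct-6-en-3-ones. Ring D closes as a seven-membered carbocycle in this stepwise (4+3) mode, the second bond being an intramolecular enol ether addition to a cyclic oxocarbenium carbon (7-exo with respect to the C5=O bond), and the furan oxygen stays as the one-atom bridge. The centres created at d1, d4 and d5 form as a mixture relative to C2' and are all erased in step 10, so nothing has to control them; C2' lies outside the reacting atoms and keeps its (R) configuration. The step needs the methoxy terminus to bond to d5 and not to d1, which the alkoxy polarisation of the furan and the hindrance at the methyl-bearing C5 should secure, and it needs ring closure to outrun loss of the C7 proton, which low temperature and the absence of base favour.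

Step 10
Reactants: 14 oxygen-bridged adduct
Product: 15 (2R)-8-methoxy-5-methyl-2-[(triisopropylsilyloxy)methyl]-3,4-dihydrocyclohepta[b]pyran-7(2H)-one
Conditions: Me3SiOTf (2.5 equiv), Et3N (4 equiv), CH2Cl2, 0 °C to rt
Reagents that add atoms: none
Why: Silyl triflate/amine opening of an 8-oxabicyclo[3.2.1]octenone: enol silylation toward d2 and silyl-assisted cleavage of the d1–O bond, then enolisation toward d4 and loss of silanolate from d5 (two β-eliminations). The product is the aromatic 2-methoxytropone with the ketone at d3 and methoxy at d4, without any redox change.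

Step 11
Reactants: 15 (2R)-8-methoxy-5-methyl-2-[(triisopropylsilyloxy)methyl]-3,4-dihydrocyclohepta[b]pyran-7(2H)-one
Product: 16 (2R)-2-(hydroxymethyl)-8-methoxy-5-methyl-3,4-dihydrocyclohepta[b]pyran-7(2H)-one
Conditions: HF·pyridine, THF/pyridine, 0 °C to rt
Reagents that add atoms: none
Why: Fluoride desilylation under buffered, non-basic conditions, so that no hydroxide or alkoxide can attack the methoxytropone.

Step 12
Reactants: 16 (2R)-2-(hydroxymethyl)-8-methoxy-5-methyl-3,4-dihydrocyclohepta[b]pyran-7(2H)-one
Product: 17 (2R)-8-methoxy-5-methyl-7-oxo-2,3,4,7-tetrahydrocyclohepta[b]pyran-2-carbaldehyde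
Conditions: Dess–Martin periodinane, NaHCO3, CH2Cl2, 0 °C; used crude
Reagents that add atoms: none
Why: Dess–Martin oxidation is neutral and should not epimerise the α-oxygenated aldehyde, which is carried on without storage.

Step 13
Reactants: 17 (2R)-8-methoxy-5-methyl-7-oxo-2,3,4,7-tetrahydrocyclohepta[b]pyran-2-carbaldehyde
Product: 18 (2R)-2-[(E)-2-iodoethenyl]-8-methoxy-5-methyl-3,4-dihydrocyclohepta[b]pyran-7(2H)-one
Conditions: CHI3, CrCl2 (divalent chromium), THF/dioxane, 0 °C to rt
Reagents that add atoms: iodoform, IC(I)I
Why: Takai iodo-olefination forms C7=C8 with (E) selectivity; the geminal dichromium reagent is not basic, so C2' should keep its configuration and ring C should stay closed.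

Step 14
Reactants: 19 (4S)-4-benzyl-3-propanoyl-1,3-oxazolidin-2-one; 20 acrolein
Product: 21 (4S)-4-benzyl-3-[(2S,3R)-3-hydroxy-2-methylpent-4-enoyl]-1,3-oxazolidin-2-one
Conditions: Bu2BOTf, Et3N, CH2Cl2, −78 to 0 °C; then pH 7 buffer, MeOH, H2O2
Reagents that add atoms: none
Why: Evans syn aldol reaction: the (Z)-boron enolate reacts through a Zimmerman–Traxler chair and the benzyl group of the auxiliary selects the enolate face, setting the future C3 (methyl) and C2 (hydroxyl) in the syn relationship and in the absolute sense.

Step 15
Reactants: 21 (4S)-4-benzyl-3-[(2S,3R)-3-hydroxy-2-methylpent-4-enoyl]-1,3-oxazolidin-2-one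
Product: 22 (4S)-4-benzyl-3-[(2S,3R)-2-methyl-3-(triethylsilyloxy)pent-4-enoyl]-1,3-oxazolidin-2-one
Conditions: Et3SiOTf, 2,6-lutidine, CH2Cl2, −78 °C
Reagents that add atoms: triethylsilyl triflate, CC[Si](CC)(CC)OS(=O)(=O)C(F)(F)F
Why: Silylation of the secondary alcohol; the ether blocks retro-aldol cleavage now and acyl transfer from the 1,3-diketone later, and is removed under mild acid in step 20.

Step 16
Reactants: 22 (4S)-4-benzyl-3-[(2S,3R)-2-methyl-3-(triethylsilyloxy)pent-4-enoyl]-1,3-oxazolidin-2-one
Product: 23 (2R,3R)-2-methyl-3-(triethylsilyloxy)pent-4-en-1-ol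
Conditions: LiBH4, MeOH (1 equiv), Et2O, 0 °C
Reagents that add atoms: none
Why: Reductive removal of the auxiliary gives the primary alcohol (future C4) without touching the two stereocentres; the auxiliary is recovered.

Step 17
Reactants: 23 (2R,3R)-2-methyl-3-(triethylsilyloxy)pent-4-en-1-ol
Product: 24 triethyl{[(3R,4S)-5-iodo-4-methylpent-1-en-3-yl]oxy}silane
Conditions: I2, PPh3, imidazole, CH2Cl2, 0 °C
Reagents that add atoms: iodine, II
Why: Appel-type iodination of the primary alcohol; the descriptor at the methyl-bearing carbon changes only because iodine changes the priorities.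

Step 18
Reactants: 24 triethyl{[(3R,4S)-5-iodo-4-methylpent-1-en-3-yl]oxy}silane; 3 acetylacetone
Product: 25 3-[(2R,3R)-2-methyl-3-(triethylsilyloxy)pent-4-en-1-yl]pentane-2,4-dione
Conditions: 3 (3 equiv), Cs2CO3, DMF, 50 °C
Reagents that add atoms: none
Why: C-alkylation of the β-diketone enolate (SN2), forming C4–a7; the iodide is β-branched, so the caesium enolate in a dipolar solvent and excess 3 are used to keep the rate up.

Step 19
Reactants: 25 3-[(2R,3R)-2-methyl-3-(triethylsilyloxy)pent-4-en-1-yl]pentane-2,4-dione
Product: 27 triethyl{[(3R,4R)-4-methyl-5-[2,4-bis(trimethylsilyloxy)penta-1,3-dien-3-yl]pent-1-en-3-yl]oxy}silane (enol ether isomers), via mono silyl enol ether 26 (not isolated)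
Conditions: Me3SiCl, Et3N, DMF, rt; pentane extraction; then LiN(iPr)2, THF, −78 °C; Me3SiCl
Reagents that add atoms: chlorotrimethylsilane, C[Si](C)(C)Cl
Why: The same double enol silylation as in step 3; the allylic silyl ether and the terminal alkene are inert to the amide base at −78 °C.

Step 20
Reactants: 27 bis(silyl enol ether) of 25
Product: 29 4-[(2R,3R)-3-hydroxy-2-methylpent-4-en-1-yl]-5-methylfuran-3(2H)-one, via bromo ketone silyl enol ether 28 (not isolated)
Conditions: N-bromosuccinimide, THF, −78 °C; K2CO3, MeOH, 0 °C; work-up; then pyridinium p-toluenesulfonate (cat.), MeOH, rt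
Reagents that add atoms: N-bromosuccinimide, O=C1CCC(=O)N1Br (its bromine is present in 28 only and leaves as bromide on ring closure)
Why: Terminal bromination of the bis(silyloxy)diene and 5-exo-tet O-alkylation as in step 4, then acid-catalysed methanolysis of the triethylsilyl ether; the monosubstituted alkene is far less nucleophilic than the dienol ether toward the bromine source.

Step 21
Reactants: 29 4-[(2R,3R)-3-hydroxy-2-methylpent-4-en-1-yl]-5-methylfuran-3(2H)-one
Product: 30 (2S,3R)-2-ethenyl-3,5-dimethyl-3,4-dihydro-2H-furo[3,4-b]pyran
Conditions: PBu3, ADDP, toluene, 0 °C to rt, 0.02 M; chromatography on Et3N-deactivated silica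
Reagents that add atoms: none
Why: Intramolecular Mitsunobu etherification as in step 7: 6-exo-tet SN2 at the allylic carbinol with inversion at C2 converts the syn aldol pattern into the trans C2/C3 relationship of ring B. The (2S) descriptor reflects the low priority of vinyl; the geometry is that of the target.

Step 22
Reactants: 30 (2S,3R)-2-ethenyl-3,5-dimethyl-3,4-dihydro-2H-furo[3,4-b]pyran; 13 3,3-dimethoxy-2-(trimethylsilyloxy)prop-1-ene
Product: 31 oxygen-bridged adduct, a 2-methoxy-5-methyl-8-oxabicyclo[3.2.1]oct-6-en-3-one fused to ring B (C4 on C6 and O1 on C7 of the bicycle; C2 and C3 as in 30; mixture of diastereomers at a1, a4, a5)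
Conditions: 13 (1.5 equiv), Me3SiOTf (10 mol %), CH2Cl2, −78 °C; Et3N quench
Reagents that add atoms: none
Why: Second use of the (4+3) cycloaddition of step 9, forming a4–a5 and a1–a2 with the same regiochemical control; the terminal alkene is not nucleophilic enough to compete with the alkoxyfuran, and C2 and C3 lie outside the reacting atoms.

Step 23
Reactants: 31 oxygen-bridged adduct
Product: 32 (2S,3R)-2-ethenyl-8-methoxy-3,5-dimethyl-3,4-dihydrocyclohepta[b]pyran-7(2H)-one
Conditions: Me3SiOTf (2.5 equiv), Et3N (4 equiv), CH2Cl2, 0 °C to rt
Reagents that add atoms: none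
Why: The same double β-elimination of the bridge oxygen as in step 10 gives the 2-methoxytropone of ring A.

Step 24
Reactants: 32 (2S,3R)-2-ethenyl-8-methoxy-3,5-dimethyl-3,4-dihydrocyclohepta[b]pyran-7(2H)-one
Product: 33 (2R,3R)-8-methoxy-3,5-dimethyl-2-[(E)-2-(4,4,5,5-tetramethyl-1,3,2-dioxaborolan-2-yl)ethenyl]-3,4-dihydrocyclohepta[b]pyran-7(2H)-one
Conditions: vinylboronic acid pinacol ester (4 equiv), second-generation Hoveyda–Grubbs catalyst RuCl2(H2IMes)(=CH-C6H4-2-OiPr) (10 mol %), CH2Cl2, 40 °C
Reagents that add atoms: vinylboronic acid pinacol ester, C=CB1OC(C)(C)C(C)(C)O1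
Why: Olefin cross-metathesis of a terminal alkene with a vinylboronate gives the (E)-alkenylboronate (C5=C6) under neutral conditions; the tropone double bonds are too substituted and electron-poor to take part.

Step 25
Reactants: 18 (2R)-2-[(E)-2-iodoethenyl]-8-methoxy-5-methyl-3,4-dihydrocyclohepta[b]pyran-7(2H)-one; 33 alkenylboronate
Product: 34 (2R,3R)-8-methoxy-2-{(1E,3E)-4-[(2R)-8-methoxy-5-methyl-7-oxo-2,3,4,7-tetrahydrocyclohepta[b]pyran-2-yl]buta-1,3-dien-1-yl}-3,5-dimethyl-3,4-dihydrocyclohepta[b]pyran-7(2H)-one
Conditions: PdCl2(dppf) (5 mol %; divalent palladium precatalyst, reduced in the flask to zerovalent palladium), AsPh3, Cs2CO3, DMF/THF/H2O, rt, degassed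
Reagents that add atoms: none
Why: Suzuki–Miyaura coupling of an alkenyl iodide with an alkenylboronate forms C6–C7 with retention of both (E) geometries; oxidative addition into the C–I bond at room temperature should be much faster than ionisation of the allylic C–O bonds, and carbonate is too weak a base to attack the methoxytropones.

Step 26
Reactants: 34 bis(methoxytropone)
Product: 35 CNP0332980.1, (2R,3R)-8-hydroxy-2-{(1E,3E)-4-[(2R)-8-hydroxy-5-methyl-7-oxo-2,3,4,7-tetrahydrocyclohepta[b]pyran-2-yl]buta-1,3-dien-1-yl}-3,5-dimethyl-3,4-dihydrocyclohepta[b]pyran-7(2H)-one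
Conditions: BCl3 (3 equiv), CH2Cl2, −78 °C, 20 min; MeOH, then aq. NaHCO3
Reagents that add atoms: none
Why: Chelation-assisted Lewis-acid demethylation: boron binds the tropone carbonyl and the neighbouring methoxy oxygen, and chloride removes the methyl group by SN2; the ring oxygens O1 and O1' are not in a chelate, and low temperature with a short reaction time should leave the dienylic ethers intact.

## Compound list

1 | (S)-2-(2,2-dimethyl-1,3-dioxolan-4-yl)ethanol | OCC[C@H]1COC(C)(C)O1 | starting material
2 | (S)-4-(2-iodoethyl)-2,2-dimethyl-1,3-dioxolane | ICC[C@H]1COC(C)(C)O1 | intermediate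
3 | acetylacetone (pentane-2,4-dione) | CC(=O)CC(C)=O | starting material
4 | 3-{2-[(4S)-2,2-dimethyl-1,3-dioxolan-4-yl]ethyl}pentane-2,4-dione | CC(=O)C(CC[C@H]1COC(C)(C)O1)C(C)=O | intermediate
5 | 3-{2-[(4S)-2,2-dimethyl-1,3-dioxolan-4-yl]ethyl}-4-(trimethylsilyloxy)pent-3-en-2-one (not isolated) | CC(=O)C(CC[C@H]1COC(C)(C)O1)=C(C)O[Si](C)(C)C | intermediate
6 | 3-{2-[(4S)-2,2-dimethyl-1,3-dioxolan-4-yl]ethyl}-2,4-bis(trimethylsilyloxy)penta-1,3-diene | C=C(O[Si](C)(C)C)C(CC[C@H]1COC(C)(C)O1)=C(C)O[Si](C)(C)C | intermediate
7 | 1-bromo-3-{2-[(4S)-2,2-dimethyl-1,3-dioxolan-4-yl]ethyl}-4-(trimethylsilyloxy)pent-3-en-2-one (not isolated) | BrCC(=O)C(CC[C@H]1COC(C)(C)O1)=C(C)O[Si](C)(C)C | intermediate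
8 | 4-{2-[(4S)-2,2-dimethyl-1,3-dioxolan-4-yl]ethyl}-5-methylfuran-3(2H)-one | CC1=C(CC[C@H]2COC(C)(C)O2)C(=O)CO1 | intermediate
9 | 4-[(3S)-3,4-dihydroxybutyl]-5-methylfuran-3(2H)-one | CC1=C(CC[C@H](O)CO)C(=O)CO1 | intermediate
10 | 4-[(3S)-3-hydroxy-4-(triisopropylsilyloxy)butyl]-5-methylfuran-3(2H)-one | CC1=C(CC[C@H](O)CO[Si](C(C)C)(C(C)C)C(C)C)C(=O)CO1 | intermediate
11 | triisopropyl{[(2R)-5-methyl-3,4-dihydro-2H-furo[3,4-b]pyran-2-yl]methoxy}silane | CC(C)[Si](C(C)C)(C(C)C)OC[C@H]1CCc2c(C)occ2O1 | intermediate
12 | 1,1-dimethoxyacetone | CC(=O)C(OC)OC | starting material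
13 | 3,3-dimethoxy-2-(trimethylsilyloxy)prop-1-ene | C=C(O[Si](C)(C)C)C(OC)OC | intermediate
14 | oxygen-bridged methoxy cycloheptenone fused to ring C, (R) at C2', diastereomers at d1, d4, d5 | CC(C)[Si](C(C)C)(C(C)C)OC[C@H]1CCC2=C(O1)C3C(OC)C(=O)CC2(C)O3 | intermediate
15 | (2R)-8-methoxy-5-methyl-2-[(triisopropylsilyloxy)methyl]-3,4-dihydrocyclohepta[b]pyran-7(2H)-one | CC(C)[Si](C(C)C)(C(C)C)OC[C@H]1CCc2c(C)cc(=O)c(OC)cc2O1 | intermediate
16 | (2R)-2-(hydroxymethyl)-8-methoxy-5-methyl-3,4-dihydrocyclohepta[b]pyran-7(2H)-one | OC[C@H]1CCc2c(C)cc(=O)c(OC)cc2O1 | intermediate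
17 | (2R)-8-methoxy-5-methyl-7-oxo-2,3,4,7-tetrahydrocyclohepta[b]pyran-2-carbaldehyde | O=C[C@H]1CCc2c(C)cc(=O)c(OC)cc2O1 | intermediate
18 | (2R)-2-[(E)-2-iodoethenyl]-8-methoxy-5-methyl-3,4-dihydrocyclohepta[b]pyran-7(2H)-one | I/C=C/[C@H]1CCc2c(C)cc(=O)c(OC)cc2O1 | intermediate
19 | (4S)-4-benzyl-3-propanoyl-1,3-oxazolidin-2-one | CCC(=O)N1[C@@H](Cc2ccccc2)COC1=O | starting material
20 | acrolein | C=CC=O | starting material
21 | (4S)-4-benzyl-3-[(2S,3R)-3-hydroxy-2-methylpent-4-enoyl]-1,3-oxazolidin-2-one | O=C(N1[C@@H](Cc2ccccc2)COC1=O)[C@@H](C)[C@H](O)C=C | intermediate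
22 | (4S)-4-benzyl-3-[(2S,3R)-2-methyl-3-(triethylsilyloxy)pent-4-enoyl]-1,3-oxazolidin-2-one | O=C(N1[C@@H](Cc2ccccc2)COC1=O)[C@@H](C)[C@H](O[Si](CC)(CC)CC)C=C | intermediate
23 | (2R,3R)-2-methyl-3-(triethylsilyloxy)pent-4-en-1-ol | OC[C@@H](C)[C@H](O[Si](CC)(CC)CC)C=C | intermediate
24 | triethyl{[(3R,4S)-5-iodo-4-methylpent-1-en-3-yl]oxy}silane | IC[C@@H](C)[C@H](O[Si](CC)(CC)CC)C=C | intermediate
25 | 3-[(2R,3R)-2-methyl-3-(triethylsilyloxy)pent-4-en-1-yl]pentane-2,4-dione | CC(=O)C(C[C@@H](C)[C@H](O[Si](CC)(CC)CC)C=C)C(C)=O | intermediate
26 | 3-[(2R,3R)-2-methyl-3-(triethylsilyloxy)pent-4-en-1-yl]-4-(trimethylsilyloxy)pent-3-en-2-one (not isolated) | CC(=O)C(C[C@@H](C)[C@H](O[Si](CC)(CC)CC)C=C)=C(C)O[Si](C)(C)C | intermediate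
27 | triethyl{[(3R,4R)-4-methyl-5-[2,4-bis(trimethylsilyloxy)penta-1,3-dien-3-yl]pent-1-en-3-yl]oxy}silane | C=C(O[Si](C)(C)C)C(C[C@@H](C)[C@H](O[Si](CC)(CC)CC)C=C)=C(C)O[Si](C)(C)C | intermediate
28 | 1-bromo-3-[(2R,3R)-2-methyl-3-(triethylsilyloxy)pent-4-en-1-yl]-4-(trimethylsilyloxy)pent-3-en-2-one (not isolated) | BrCC(=O)C(C[C@@H](C)[C@H](O[Si](CC)(CC)CC)C=C)=C(C)O[Si](C)(C)C | intermediate
29 | 4-[(2R,3R)-3-hydroxy-2-methylpent-4-en-1-yl]-5-methylfuran-3(2H)-one | CC1=C(C[C@@H](C)[C@H](O)C=C)C(=O)CO1 | intermediate
30 | (2S,3R)-2-ethenyl-3,5-dimethyl-3,4-dihydro-2H-furo[3,4-b]pyran | C=C[C@H]1[C@H](C)Cc2c(C)occ2O1 | intermediate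
31 | oxygen-bridged methoxy cycloheptenone fused to ring B, C2 and C3 as in 30, diastereomers at a1, a4, a5 | C=C[C@H]1[C@H](C)CC2=C(O1)C3C(OC)C(=O)CC2(C)O3 | intermediate
32 | (2S,3R)-2-ethenyl-8-methoxy-3,5-dimethyl-3,4-dihydrocyclohepta[b]pyran-7(2H)-one | C=C[C@H]1[C@H](C)Cc2c(C)cc(=O)c(OC)cc2O1 | intermediate
33 | (2R,3R)-8-methoxy-3,5-dimethyl-2-[(E)-2-(4,4,5,5-tetramethyl-1,3,2-dioxaborolan-2-yl)ethenyl]-3,4-dihydrocyclohepta[b]pyran-7(2H)-one | CC1(C)OB(/C=C/[C@H]2[C@H](C)Cc3c(C)cc(=O)c(OC)cc3O2)OC1(C)C | intermediate
34 | (2R,3R)-8-methoxy-2-{(1E,3E)-4-[(2R)-8-methoxy-5-methyl-7-oxo-2,3,4,7-tetrahydrocyclohepta[b]pyran-2-yl]buta-1,3-dien-1-yl}-3,5-dimethyl-3,4-dihydrocyclohepta[b]pyran-7(2H)-one | Cc1cc(=O)c(OC)cc2c1C[C@@H](C)[C@H](/C=C/C=C/[C@H]1CCc3c(C)cc(=O)c(OC)cc3O1)O2 | intermediate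
35 | CNP0332980.1, the (2R,3R,2'R) bis(tropolone) | Cc1cc(=O)c(O)cc2c1C[C@@H](C)[C@H](/C=C/C=C/[C@H]1CCc3c(C)cc(=O)c(O)cc3O1)O2 | target

## Step count and least certain steps

Total: 26 steps. Longest linear sequence: 14 steps (steps 1–7, 9–13, 25, 26, from 1). The left half takes 13 steps in line (steps 14–26) and the reagent 13 takes one step (step 8).

**Steps 9 and 22 (key step).** The most likely failure is loss of the C7 proton from the first cationic intermediate, which re-aromatises the furan and gives substitution in place of annulation. The alkoxyfuran is a very good nucleophile but the neutral silyl enol ether is only a moderate internal trap. A second risk is first bond formation at the CH2 terminus of the cation, which would move the methoxy group to d2 (a2), and a third is acid-induced oligomerisation of the furan. Fallback, from 11 (or 30) back to 14 (or 31): the same methoxy-oxyallyl unit is generated without any Lewis acid from 1-chloro-3-methoxypropan-2-one with Et3N in 2,2,2-trifluoroethanol. After the first bond the closing nucleophile is then an enolate and not a silyl enol ether, which should make ring closure faster than proton loss. This fallback makes no new compound (F0).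

**Step 18.** The SN2 reaction at a β-branched iodide may be so slow that O-alkylation of the enolate and deacetylation of the product take over. Fallback, from 24 back to 25: zinc insertion (Zn dust, LiCl, THF) gives the alkylzinc iodide F1. Negishi coupling of F1 with 4-iodo-3,5-dimethylisoxazole (Pd(OAc)2, SPhos; divalent palladium precatalyst reduced to zerovalent palladium) gives the 4-alkyl-3,5-dimethylisoxazole F2, a masked 1,3-diketone. Reductive N–O cleavage with Mo(CO)6 in wet acetonitrile gives the enaminone F3, and mild aqueous acid (oxalic acid, THF) hydrolyses it to 25.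

**Steps 7 and 21.** The furanone may be too weak an acid to protonate the betaine, so that the activated alcohol is consumed by the hydrazide or by elimination; for 29 the carbinol is also hindered and allylic, which invites elimination to a diene. Fallback, from 10 back to 11: selective O-sulfonylation (MsCl, Et3N, −20 °C) gives the methanesulfonate F4, and Cs2CO3 in DMF generates the furan-3-olate, whose oxygen displaces the sulfonate (6-exo-tet, inversion as before). From 29 back to 30, the allylic methanesulfonate F5 is made at −40 °C and cyclised in the same flask with Cs2CO3.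

**Step 25.** Zerovalent palladium may ionise the allylic C2–O1 or C2'–O1' bond of 18, 33 or 34 to a π-allyl complex, which would scramble C2 or C2' or open a pyran ring; protodeboronation of 33 is a lesser risk. Fallback, from 32 and 17 back to 34, without palladium at the junction: cross-metathesis of 32 with diethyl allylphosphonate (same ruthenium catalyst) gives the allylic phosphonate F6. LiN(SiMe3)2 is added at −78 °C to a mixture of F6 and aldehyde 17 (Horner–Wadsworth–Emmons olefination forming C7=C8), so that the anion is trapped before it can expel O1 by 1,4-elimination.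

**Step 26.** Once boron is bound to a tropone, the ring oxygen becomes a better leaving group, and the dienylic C2–O1 or C2'–O1' bond may ionise to a pentadienyl cation or be opened by chloride. Fallback, from 34 back to 35: the methoxy groups are removed at the ring carbon instead of at the methyl carbon. Dilute LiOH in aqueous THF at 0 °C to rt should hydrolyse the vinylogous esters by addition–elimination at C8 and C8' (the most electrophilic tropone position, next to the carbonyl), followed by acidification to pH 5. No Lewis acid is involved and the fallback makes no new compound (F0).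

## Further compounds

F0 | step 9 | none | none
F0 | step 22 | none | none
F1 | step 18 | iodo[(2S,3R)-2-methyl-3-(triethylsilyloxy)pent-4-en-1-yl]zinc | I[Zn]C[C@@H](C)[C@H](O[Si](CC)(CC)CC)C=C
F2 | step 18 | 3,5-dimethyl-4-[(2R,3R)-2-methyl-3-(triethylsilyloxy)pent-4-en-1-yl]isoxazole | Cc1noc(C)c1C[C@@H](C)[C@H](O[Si](CC)(CC)CC)C=C
F3 | step 18 | (Z)-4-amino-3-[(2R,3R)-2-methyl-3-(triethylsilyloxy)pent-4-en-1-yl]pent-3-en-2-one | N/C(C)=C(/C[C@@H](C)[C@H](O[Si](CC)(CC)CC)C=C)C(C)=O
F4 | step 7 | (2S)-4-(2-methyl-4-oxo-4,5-dihydrofuran-3-yl)-1-(triisopropylsilyloxy)butan-2-yl methanesulfonate | CC1=C(CC[C@H](OS(C)(=O)=O)CO[Si](C(C)C)(C(C)C)C(C)C)C(=O)CO1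
F5 | step 21 | (3R,4R)-4-methyl-5-(2-methyl-4-oxo-4,5-dihydrofuran-3-yl)pent-1-en-3-yl methanesulfonate | CC1=C(C[C@@H](C)[C@H](OS(C)(=O)=O)C=C)C(=O)CO1
F6 | step 25 | diethyl {(2E)-3-[(2R,3R)-8-methoxy-3,5-dimethyl-7-oxo-2,3,4,7-tetrahydrocyclohepta[b]pyran-2-yl]prop-2-en-1-yl}phosphonate | CCOP(=O)(C/C=C/[C@H]1[C@H](C)Cc2c(C)cc(=O)c(OC)cc2O1)OCC
F0 | step 26 | none | none
A1 | alternative 1 | bis(pyran-4-one) with the diene and all three centres in place | Cc1cc(=O)c(OC)cc2c1C(=O)[C@@H](C)[C@H](/C=C/C=C/[C@H]1CC(=O)c3c(C)cc(=O)c(OC)cc3O1)O2
A2 | alternative 1 | (1E,3E)-1,4-bis(4,4,5,5-tetramethyl-1,3,2-dioxaborolan-2-yl)buta-1,3-diene | CC1(C)OB(/C=C/C=C/B2OC(C)(C)C(C)(C)O2)OC1(C)C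
A3 | alternative 1 | 8-methoxy-3,5-dimethylcyclohepta[b]pyran-4,7-dione | Cc1cc(=O)c(OC)cc2occ(C)c(=O)c12
A4 | alternative 1 | 8-methoxy-5-methylcyclohepta[b]pyran-4,7-dione | Cc1cc(=O)c(OC)cc2occc(=O)c12
A5 | alternative 2 | open-chain bis(dimethoxytroponoid) diene bis(triethylsilyl ether) | Cc1cc(=O)c(OC)cc(OC)c1C[C@@H](C)[C@H](/C=C/C=C/[C@H](O[Si](CC)(CC)CC)CCc1c(C)cc(=O)c(OC)cc1OC)O[Si](CC)(CC)CC
A6 | alternative 2 | tetraene bis(triethylsilyl ether), configuration as in A5 | C=C(C)[C@H](/C=C/C=C/[C@H](O[Si](CC)(CC)CC)C=C)O[Si](CC)(CC)CC
A7 | alternative 2 | 5-bromo-2,4-dimethoxy-6-methylcyclohepta-2,4,6-trien-1-one | Cc1cc(=O)c(OC)cc(OC)c1Br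
A8 | alternative 3 | oxygen-bridged cycloheptadienone fused to ring B | CC1=CC(=O)C2C=C3C1(O2)C[C@@H](C)[C@H](CO[Si](C)(C)C(C)(C)C)O3
A9 | alternative 3 | 6-acetoxy-5-methyl-2H-pyran-3(6H)-one carrying at C6 the C4–C3–C2 chain with an ethynyl ether on the C2 oxygen | CC1=CC(=O)COC1(OC(C)=O)C[C@@H](C)[C@H](CO[Si](C)(C)C(C)(C)C)OC#C
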